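The constants used here stand for no real mixture; what happens was integrated by code.

The constants describe a flask in which a molecule of E stands at a fork: Z carries it on towards J, while J, once formed, can take it away as E.J.

    E + Z → E.Z (k1 = 0.0018 M⁻¹ min⁻¹, Ea1 = 55.0 kJ mol⁻¹)
    E + J → E.J (k2 = 4.1 × 10⁻⁴ M⁻¹ min⁻¹, Ea2 = 84.0 kJ mol⁻¹)
    Z + G → Z.G (k3 = 0.0013 M⁻¹ min⁻¹, Ea3 = 66.0 kJ mol⁻¹)
    E.Z + Z.G → J (k4 = 0.0024 M⁻¹ min⁻¹, Ea4 = 75.0 kJ mol⁻¹)
    (constants at 0 °C)

| setting | cedar | maple | oak | ash |
|---|---|---|---|---|
| E | 0.30 M | 0.30 M | 0.30 M | 0.30 M |
| G | 1.80 equiv | 1.80 equiv | 1.80 equiv | 1.80 equiv |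
| Z | 1.80 equiv | 1.80 equiv | 1.80 equiv | 1.80 equiv |
| temperature | 25 °C | 0 °C | 50 °C | −25 °C |
| time | 4.0 d | 4.0 d | 4.0 d | 4.0 d |

- percentages count the E that a species holds: one E.J counts as two
- the list of constants is for 0 °C, to be carried to other temperatures by the activation energies

* the flask that comes out highest in amount of J, in percent of the E charged, or "all alike" when all lie within 1.5 percentage points (cedar / maple / oak / ash / all alike)
* J at the end, in percent of the E charged, cedar
* J at the end, in percent of the E charged, maple
* J at the end, in percent of the E charged, oak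
* J at the end, in percent of the E charged, ash

The next run has to fix a bath and a reading for the same charge, so follow one free molecule of E. Its chances of meeting Z and J stand as the constant of E + Z times Z against the constant of E + J times J. Free E cancels, and the two chances are equal when J, over Z, both as fractions of the E charged, reaches the ratio of the constants at 0 °C:

0.0018 M⁻¹ min⁻¹ / 4.1 × 10⁻⁴ M⁻¹ min⁻¹ = 4.39

This J-to-Z ratio, at which an E is as likely to be captured as carried on, is the crossover ratio, the selectivity factor of the fork in maple.

Warming moves it against J, because capture has the higher activation energy, 84.0 kJ mol⁻¹ against 55.0 kJ mol⁻¹. The step Z + G speeds up 1700 times from ash to oak, and logarithms scale with activation energy, so over that span capture gains on carrying-on by a factor of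

exp(ln(1700) × (84.0 kJ mol⁻¹ − 55.0 kJ mol⁻¹) / 66.0 kJ mol⁻¹) = 26.1

In maple the time constant of E against the Z charged is

1 / (0.0018 M⁻¹ min⁻¹ × 1.80 equiv × 0.30 M) = 0.714 d

The run of 4.0 d is longer than this, by 5.60 time constants, so the fork is reached within the run. Each J consumes two Z, one through E.Z and one through Z.G, so Z is the limiting reagent. At the start of maple, one molecule of Z meets E or G in the ratio of the constant of E + Z to that of Z + G times the G charged, so its chance of joining E is

0.0018 M⁻¹ min⁻¹ / (0.0018 M⁻¹ min⁻¹ + 0.0013 M⁻¹ min⁻¹ × 1.80 equiv) = 43.5%

Holding this start share through the run, as an estimate, the Z charged makes E.Z for 78.3% of the E charged. With E taken at 0.5 of its charge over the run, a J escapes capture with a chance of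

exp(−0.5 × 4.1 × 10⁻⁴ M⁻¹ min⁻¹ × 0.30 M × 4.0 d) = 70.2%

The product gives the estimate for J in maple, 54.9% of the E charged. This reckoning gives no time constant for ash. The plan for the next run is to keep the charge, run at the temperature of maple, and watch J over Z against the crossover ratio.

The forecast names maple, with 20% for cedar, 48% for maple, 1% for oak and 0.5% for ash, holding that “the 0 °C flask wins, having run far enough while capture by E stays modest”. Its figure for maple lies below the estimate reckoned here.

The simulation gives maple, with 20.8% for cedar, 50.3% for maple, 1.69% for oak and 0.539% for ash, and the forecast stands.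

In maple at 4.00 d, J holds 50.3% of the E charged and Z 3.30% of its own charge, so J over Z is 8.48, above the crossover ratio of 4.39. The 24.2% of E still free in maple is now met by J more often than by Z, and maple left to 40.0 d holds 42.8% J against 50.3%. The neighbouring flask, maple read at 2.5 d, holds 39.9% J and 8.72% Z, a ratio of 2.54, still below the crossover, with E.J at 6.49%.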